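**Retrosynthetic overview**

- Feature: chain C2 (chain numbering: C1 methyl, C2 carbinol carbon on chromene C6, C3 methylene, C4 methine on benzofuran C2, C5 methyl) is fully substituted, carrying chromene C6, a methyl group, oxygen and the C3 methylene that leads on to C4. This is the pattern left when an isopropenyl boron ate complex is difunctionalized across its C=C bond.
- Key disconnection: chromene C6–C2 and C3–C4 are made together from the chromenyl pinacol boronate, isopropenyllithium and a 1-(benzofuran-2-yl)vinyl triflate by enantioselective palladium-catalysed conjunctive coupling. C2–O then comes from C2–B oxidation with retention, and C4–H from hydroxyl-directed hydrogenation of the C4 methylidene.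
- Ring order: the pyran ring of the chromene (propargyl ether Claisen cascade on 4-bromo-3-methoxyphenol) and the furan ring (Sonogashira coupling, then 5-endo-dig closure on 5-iodo-2,4-dihydroxyacetophenone) are both in place before the coupling. No ring is formed afterwards.
- Protection: the 5-acetyl group travels as a dioxolane and is unmasked at the boronic ester stage; the phenol is a triisopropylsilyl (TIPS) ether removed last with fluoride. The tertiary carbinol, benzylic to a 2,4-dioxygenated ring, therefore never meets acid.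

Key step: step 11

Assumption: the ligand antipodes named in steps 11 and 14 are assigned by analogy with related substrates. The sense of induction would be checked on the first run and the mirror-image ligand used if it proves opposite.

Remark: ketals 13, 15, 17 and 21 and carbinols 23–25 are acid-labile and would be purified on Et3N-deactivated silica.

**Route**

Step 1
Reactants: 1 4-bromo-3-methoxyphenol; 2 3-chloro-3-methylbut-1-yne
Product: 3 1-bromo-2-methoxy-4-[(2-methylbut-3-yn-2-yl)oxy]benzene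
Conditions: CuCl2·2H2O (1 mol %), DBU, MeCN, 0 °C
Reagents that add atoms: none
Why: Copper-catalysed propargylic substitution by the phenoxide should give the hindered tertiary propargyl aryl ether cleanly, without C-alkylation.

Step 2
Reactants: 3 1-bromo-2-methoxy-4-[(2-methylbut-3-yn-2-yl)oxy]benzene
Product: 5 6-bromo-7-methoxy-2,2-dimethyl-2H-chromene, via allenylphenol 4 (not isolated)
Conditions: N,N-diethylaniline, 190 °C
Reagents that add atoms: none
Why: Aryl propargyl ether Claisen rearrangement to 4, then 1,5-hydrogen shift and oxa-6π electrocyclization, closes the pyran ring; the rearrangement should prefer the free ortho carbon para to the methoxy group over the one flanked by two oxygens, giving the 6-bromo-7-methoxy isomer.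

Step 3
Reactants: 5 6-bromo-7-methoxy-2,2-dimethyl-2H-chromene
Product: 6 2-(7-methoxy-2,2-dimethyl-2H-chromen-6-yl)-4,4,5,5-tetramethyl-1,3,2-dioxaborolane
Conditions: B2pin2, Pd(dppf)Cl2 (3 mol %), KOAc, 1,4-dioxane, 90 °C
Reagents that add atoms: bis(pinacolato)diboron, CC1(C)OB(OC1(C)C)B1OC(C)(C)C(C)(C)O1
Why: Miyaura borylation of the electron-rich aryl bromide is tolerant of the chromene alkene and gives a halide-free boronic ester after chromatography.

Step 4
Reactants: 7 1-(2,4-dihydroxyphenyl)ethanone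
Product: 8 1-(2,4-dihydroxy-5-iodophenyl)ethanone
Conditions: ICl, AcOH, rt
Reagents that add atoms: iodine monochloride, ClI
Why: Electrophilic aromatic iodination under acidic conditions should go to C5, which is ortho to the 4-hydroxyl, para to the chelated 2-hydroxyl and less hindered than C3 between the two oxygens.

Step 5
Reactants: 8 1-(2,4-dihydroxy-5-iodophenyl)ethanone
Product: 9 1-{2,4-dihydroxy-5-[(trimethylsilyl)ethynyl]phenyl}ethanone
Conditions: ethynyltrimethylsilane, Pd(PPh3)2Cl2 (2 mol %), CuI (4 mol %), Et3N, THF, rt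
Reagents that add atoms: ethynyltrimethylsilane, C#C[Si](C)(C)C
Why: Sonogashira coupling of the aryl iodide proceeds with free phenols, and any 2-silylbenzofuran formed by early ring closure converges on the same product in step 6.

Step 6
Reactants: 9 1-{2,4-dihydroxy-5-[(trimethylsilyl)ethynyl]phenyl}ethanone
Product: 11 1-(6-hydroxy-1-benzofuran-5-yl)ethanone, via terminal alkyne 10 (not isolated)
Conditions: TBAF (3 equiv), THF, 65 °C
Reagents that add atoms: none
Why: Fluoride C-desilylation followed by base-mediated 5-endo-dig hydroalkoxylation closes the furan ring, and only the 4-hydroxyl is ortho to the alkyne, so the 5-acetyl-6-hydroxy pattern is fixed.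

Step 7
Reactants: 11 1-(6-hydroxy-1-benzofuran-5-yl)ethanone
Product: 12 1-{6-[(triisopropylsilyl)oxy]-1-benzofuran-5-yl}ethanone
Conditions: TIPSCl, imidazole, DMAP (cat.), DMF, 50 °C
Reagents that add atoms: chlorotriisopropylsilane, CC(C)[Si](Cl)(C(C)C)C(C)C
Why: O-Silylation of the phenol gives an aryl TIPS ether that should withstand organolithium, amide base, mild acid and mildly basic peroxide, and is removable with fluoride.

Step 8
Reactants: 12 1-{6-[(triisopropylsilyl)oxy]-1-benzofuran-5-yl}ethanone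
Product: 13 triisopropyl{[5-(2-methyl-1,3-dioxolan-2-yl)-1-benzofuran-6-yl]oxy}silane
Conditions: (TMSOCH2)2, TMSOTf (5 mol %), CH2Cl2, −78 to −20 °C; pyridine quench
Reagents that add atoms: 1,2-bis(trimethylsilyloxy)ethane, C[Si](C)(C)OCCO[Si](C)(C)C
Why: Silyl triflate-catalysed ketalization with the bis-silyl ether of ethylene glycol is driven by formation of hexamethyldisiloxane, which overcomes the low electrophilicity of the electron-rich, ortho-substituted aryl ketone.

Step 9
Reactants: 13 triisopropyl{[5-(2-methyl-1,3-dioxolan-2-yl)-1-benzofuran-6-yl]oxy}silane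
Product: 15 1-{5-(2-methyl-1,3-dioxolan-2-yl)-6-[(triisopropylsilyl)oxy]-1-benzofuran-2-yl}ethanone, via 2-lithiobenzofuran 14 (not isolated)
Conditions: n-BuLi, THF, −78 °C; MeC(O)N(OMe)Me, −78 to 0 °C; H2O
Reagents that add atoms: N-methoxy-N-methylacetamide, CC(=O)N(C)OC
Why: Heteroaryl lithiation at benzofuran C2, the most acidic C–H, followed by Weinreb ketone synthesis stops at the methyl ketone through the chelated tetrahedral adduct.

Step 10
Reactants: 15 1-{5-(2-methyl-1,3-dioxolan-2-yl)-6-[(triisopropylsilyl)oxy]-1-benzofuran-2-yl}ethanone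
Product: 17 1-{5-(2-methyl-1,3-dioxolan-2-yl)-6-[(triisopropylsilyl)oxy]-1-benzofuran-2-yl}ethenyl trifluoromethanesulfonate, via potassium enolate 16 (not isolated)
Conditions: KN(SiMe3)2, THF, −78 °C; PhNTf2, −78 to 0 °C
Reagents that add atoms: N-phenylbis(trifluoromethanesulfonimide), O=S(=O)(N(c1ccccc1)S(=O)(=O)C(F)(F)F)C(F)(F)F
Why: Enolate O-triflation of the only enolizable ketone (the other acetyl is ketalized) gives the terminal enol triflate, which would be filtered through deactivated silica and used promptly.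

Step 11
Reactants: 6 2-(7-methoxy-2,2-dimethyl-2H-chromen-6-yl)-4,4,5,5-tetramethyl-1,3,2-dioxaborolane; 18 2-bromopropene; 17 1-{5-(2-methyl-1,3-dioxolan-2-yl)-6-[(triisopropylsilyl)oxy]-1-benzofuran-2-yl}ethenyl trifluoromethanesulfonate
Product: 21 2-[(2R)-2-(7-methoxy-2,2-dimethyl-2H-chromen-6-yl)-4-{5-(2-methyl-1,3-dioxolan-2-yl)-6-[(triisopropylsilyl)oxy]-1-benzofuran-2-yl}pent-4-en-2-yl]-4,4,5,5-tetramethyl-1,3,2-dioxaborolane, via isopropenyllithium 19 (not isolated), via lithium ate complex 20 (not isolated)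
Conditions: 18, t-BuLi (2 equiv), Et2O, −78 °C; 6 (1.05 equiv), −78 °C to rt; solvent exchanged for THF; KOTf (2 equiv), Pd(OAc)2 (3 mol %), (RP,RP)-1,1'-bis[bis(4-methoxy-3,5-dimethylphenyl)phosphino]-2,2'-bis[(S)-(dimethylamino)(phenyl)methyl]ferrocene (3.6 mol %), 17 (0.8 equiv), 60 °C
Reagents that add atoms: none
Why: Zerovalent palladium, formed in the flask from Pd(OAc)2 and the bisphosphine, adds oxidatively to the C–O bond of 17; the resulting cationic alkenyl complex of divalent palladium binds the isopropenyl alkene of 20 and induces a 1,2-shift of the chromenyl group from boron to the boron-bearing carbon, anti to the metal, which makes chromene C6–C2 and places palladium on C3, and reductive elimination then joins C3 to C4. This is the known palladium-catalysed conjunctive cross-coupling of α-substituted alkenylboron ate complexes with alkenyl triflates, which delivers tertiary boronic esters. No ring is closed. The one new stereocentre, C2, is controlled by the chiral ferrocenyl bisphosphine, which selects the face of the isopropenyl unit that binds palladium, and the anti-periplanar migration turns that choice into the (R) boronate. The step needs the metallate shift to outrun direct Suzuki-type transfer of the chromenyl or isopropenyl group to palladium, which is secured by the triflate leaving group, by KOTf precipitating the bromide brought in with 19, and by the wide-bite-angle ligand. C2 bears no hydrogen, so the alkylpalladium intermediate cannot undergo β-hydride elimination, and the ketal and silyl ether keep carbonyl and acidic sites away from 19.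

Step 12
Reactants: 21 2-[(2R)-2-(7-methoxy-2,2-dimethyl-2H-chromen-6-yl)-4-{5-(2-methyl-1,3-dioxolan-2-yl)-6-[(triisopropylsilyl)oxy]-1-benzofuran-2-yl}pent-4-en-2-yl]-4,4,5,5-tetramethyl-1,3,2-dioxaborolane
Product: 22 2-[(2R)-4-{5-acetyl-6-[(triisopropylsilyl)oxy]-1-benzofuran-2-yl}-2-(7-methoxy-2,2-dimethyl-2H-chromen-6-yl)pent-4-en-2-yl]-4,4,5,5-tetramethyl-1,3,2-dioxaborolane
Conditions: PPTS (0.2 equiv), THF/H2O (4:1), 40 °C
Reagents that add atoms: water, O
Why: Acid-catalysed ketal hydrolysis passes through an oxocarbenium ion stabilized by the ortho and para oxygens, so pyridinium catalysis should suffice and leave the aryl TIPS ether, the tertiary C–B bond, the alkenylbenzofuran and the chromene untouched, and doing it here keeps acid away from the later carbinol.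

Step 13
Reactants: 22 2-[(2R)-4-{5-acetyl-6-[(triisopropylsilyl)oxy]-1-benzofuran-2-yl}-2-(7-methoxy-2,2-dimethyl-2H-chromen-6-yl)pent-4-en-2-yl]-4,4,5,5-tetramethyl-1,3,2-dioxaborolane
Product: 23 (2S)-4-{5-acetyl-6-[(triisopropylsilyl)oxy]-1-benzofuran-2-yl}-2-(7-methoxy-2,2-dimethyl-2H-chromen-6-yl)pent-4-en-2-ol
Conditions: NaBO3·4H2O (5 equiv), THF/H2O (1:1), rt
Reagents that add atoms: sodium perborate (NaBO3·4H2O, dimeric peroxoborate), [Na+].[Na+].O[B-]1(O)OO[B-](O)(O)OO1
Why: Peroxide oxidation of the C–B bond moves C2 from boron to oxygen with retention, turning the (R) boronate into the (S) carbinol, and mildly basic perborate should spare the silylated phenol and so give no Dakin-type cleavage of the aryl ketone.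

Step 14
Reactants: 23 (2S)-4-{5-acetyl-6-[(triisopropylsilyl)oxy]-1-benzofuran-2-yl}-2-(7-methoxy-2,2-dimethyl-2H-chromen-6-yl)pent-4-en-2-ol
Product: 24 (2S,4S)-4-{5-acetyl-6-[(triisopropylsilyl)oxy]-1-benzofuran-2-yl}-2-(7-methoxy-2,2-dimethyl-2H-chromen-6-yl)pentan-2-ol
Conditions: H2 (70 atm), [Rh(nbd)((R)-BINAP)]BF4 (5 mol %), CH2Cl2 (filtered through basic alumina), rt
Reagents that add atoms: none
Why: Hydroxyl-directed homogeneous hydrogenation: the C2 hydroxyl holds the cationic rhodium centre on the homoallylic 1,1-disubstituted alkene, so this alkene is reduced in preference to the remote, hindered chromene alkene, and within the chelate the chiral bisphosphine selects the Re face of C4 for hydrogen delivery (double stereodifferentiation with C2) to set (4S), while high pressure suppresses alkene isomerization.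

Step 15
Reactants: 24 (2S,4S)-4-{5-acetyl-6-[(triisopropylsilyl)oxy]-1-benzofuran-2-yl}-2-(7-methoxy-2,2-dimethyl-2H-chromen-6-yl)pentan-2-ol
Product: 25 (2S,4S)-4-(5-acetyl-6-hydroxy-1-benzofuran-2-yl)-2-(7-methoxy-2,2-dimethyl-2H-chromen-6-yl)pentan-2-ol
Conditions: TBAF (1.1 equiv), THF, 0 °C; pH 7 phosphate buffer
Reagents that add atoms: none
Why: Fluoride desilylation of the aryl silyl ether is fast and non-acidic, so neither stereocentre nor the labile carbinol is disturbed.

**Compound list**

1 | 4-bromo-3-methoxyphenol | COc1cc(O)ccc1Br | starting material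
2 | 3-chloro-3-methylbut-1-yne | CC(C)(Cl)C#C | starting material
3 | 1-bromo-2-methoxy-4-[(2-methylbut-3-yn-2-yl)oxy]benzene | COc1cc(OC(C)(C)C#C)ccc1Br | intermediate
4 | 4-bromo-5-methoxy-2-(3-methylbuta-1,2-dien-1-yl)phenol | COc1cc(O)c(C=C=C(C)C)cc1Br | intermediate (not isolated)
5 | 6-bromo-7-methoxy-2,2-dimethyl-2H-chromene | COc1cc2c(cc1Br)C=CC(C)(C)O2 | intermediate
6 | 2-(7-methoxy-2,2-dimethyl-2H-chromen-6-yl)-4,4,5,5-tetramethyl-1,3,2-dioxaborolane | COc1cc2c(cc1B1OC(C)(C)C(C)(C)O1)C=CC(C)(C)O2 | intermediate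
7 | 1-(2,4-dihydroxyphenyl)ethanone | CC(=O)c1ccc(O)cc1O | starting material
8 | 1-(2,4-dihydroxy-5-iodophenyl)ethanone | CC(=O)c1cc(I)c(O)cc1O | intermediate
9 | 1-{2,4-dihydroxy-5-[(trimethylsilyl)ethynyl]phenyl}ethanone | CC(=O)c1cc(C#C[Si](C)(C)C)c(O)cc1O | intermediate
10 | 1-(5-ethynyl-2,4-dihydroxyphenyl)ethanone | CC(=O)c1cc(C#C)c(O)cc1O | intermediate (not isolated)
11 | 1-(6-hydroxy-1-benzofuran-5-yl)ethanone | CC(=O)c1cc2ccoc2cc1O | intermediate
12 | 1-{6-[(triisopropylsilyl)oxy]-1-benzofuran-5-yl}ethanone | CC(=O)c1cc2ccoc2cc1O[Si](C(C)C)(C(C)C)C(C)C | intermediate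
13 | triisopropyl{[5-(2-methyl-1,3-dioxolan-2-yl)-1-benzofuran-6-yl]oxy}silane | CC1(OCCO1)c1cc2ccoc2cc1O[Si](C(C)C)(C(C)C)C(C)C | intermediate
14 | {5-(2-methyl-1,3-dioxolan-2-yl)-6-[(triisopropylsilyl)oxy]-1-benzofuran-2-yl}lithium | [Li]c1cc2cc(C3(C)OCCO3)c(O[Si](C(C)C)(C(C)C)C(C)C)cc2o1 | intermediate (not isolated)
15 | 1-{5-(2-methyl-1,3-dioxolan-2-yl)-6-[(triisopropylsilyl)oxy]-1-benzofuran-2-yl}ethanone | CC(=O)c1cc2cc(C3(C)OCCO3)c(O[Si](C(C)C)(C(C)C)C(C)C)cc2o1 | intermediate
16 | potassium 1-{5-(2-methyl-1,3-dioxolan-2-yl)-6-[(triisopropylsilyl)oxy]-1-benzofuran-2-yl}ethenolate | [K+].[O-]C(=C)c1cc2cc(C3(C)OCCO3)c(O[Si](C(C)C)(C(C)C)C(C)C)cc2o1 | intermediate (not isolated)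
17 | 1-{5-(2-methyl-1,3-dioxolan-2-yl)-6-[(triisopropylsilyl)oxy]-1-benzofuran-2-yl}ethenyl trifluoromethanesulfonate | C=C(OS(=O)(=O)C(F)(F)F)c1cc2cc(C3(C)OCCO3)c(O[Si](C(C)C)(C(C)C)C(C)C)cc2o1 | intermediate
18 | 2-bromopropene | CC(Br)=C | starting material
19 | isopropenyllithium | [Li]C(C)=C | intermediate (not isolated)
20 | lithium (7-methoxy-2,2-dimethyl-2H-chromen-6-yl)(prop-1-en-2-yl)(pinacolato)borate | [Li+].COc1cc2c(cc1[B-]1(C(C)=C)OC(C)(C)C(C)(C)O1)C=CC(C)(C)O2 | intermediate (not isolated)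
21 | 2-[(2R)-2-(7-methoxy-2,2-dimethyl-2H-chromen-6-yl)-4-{5-(2-methyl-1,3-dioxolan-2-yl)-6-[(triisopropylsilyl)oxy]-1-benzofuran-2-yl}pent-4-en-2-yl]-4,4,5,5-tetramethyl-1,3,2-dioxaborolane | COc1cc2c(cc1[C@@](C)(B1OC(C)(C)C(C)(C)O1)CC(=C)c1cc3cc(C4(C)OCCO4)c(O[Si](C(C)C)(C(C)C)C(C)C)cc3o1)C=CC(C)(C)O2 | intermediate
22 | 2-[(2R)-4-{5-acetyl-6-[(triisopropylsilyl)oxy]-1-benzofuran-2-yl}-2-(7-methoxy-2,2-dimethyl-2H-chromen-6-yl)pent-4-en-2-yl]-4,4,5,5-tetramethyl-1,3,2-dioxaborolane | COc1cc2c(cc1[C@@](C)(B1OC(C)(C)C(C)(C)O1)CC(=C)c1cc3cc(C(C)=O)c(O[Si](C(C)C)(C(C)C)C(C)C)cc3o1)C=CC(C)(C)O2 | intermediate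
23 | (2S)-4-{5-acetyl-6-[(triisopropylsilyl)oxy]-1-benzofuran-2-yl}-2-(7-methoxy-2,2-dimethyl-2H-chromen-6-yl)pent-4-en-2-ol | COc1cc2c(cc1[C@@](C)(O)CC(=C)c1cc3cc(C(C)=O)c(O[Si](C(C)C)(C(C)C)C(C)C)cc3o1)C=CC(C)(C)O2 | intermediate
24 | (2S,4S)-4-{5-acetyl-6-[(triisopropylsilyl)oxy]-1-benzofuran-2-yl}-2-(7-methoxy-2,2-dimethyl-2H-chromen-6-yl)pentan-2-ol | COc1cc2c(cc1[C@@](C)(O)C[C@H](C)c1cc3cc(C(C)=O)c(O[Si](C(C)C)(C(C)C)C(C)C)cc3o1)C=CC(C)(C)O2 | intermediate
25 | (2S,4S)-4-(5-acetyl-6-hydroxy-1-benzofuran-2-yl)-2-(7-methoxy-2,2-dimethyl-2H-chromen-6-yl)pentan-2-ol | COc1cc2c(cc1[C@@](C)(O)C[C@H](C)c1cc3cc(C(C)=O)c(O)cc3o1)C=CC(C)(C)O2 | target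

**Count**

Total steps: 15. Longest linear sequence: 12 steps (steps 4–15, from 7).

**Steps most likely to fail**

Step 11. At the congested, ortho-methoxy-substituted boron centre, direct transfer of the chromenyl or isopropenyl group to palladium may overtake the metallate shift. Residual bromide may also shut down the cationic pathway, or the face selection at the isopropenyl unit may be low. The fallback builds the same C2–B centre by lithiation–borylation, setting out from 5 and 17 and returning at 21.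
- From 5, bromine–lithium exchange (n-BuLi, THF, −78 °C) gives (7-methoxy-2,2-dimethyl-2H-chromen-6-yl)lithium F1. Acylation with N-methoxy-N-methylacetamide gives 1-(7-methoxy-2,2-dimethyl-2H-chromen-6-yl)ethanone F2.
- Asymmetric transfer hydrogenation (RuCl(p-cymene)[(R,R)-TsDPEN], HCO2H/Et3N) should give (1R)-1-(7-methoxy-2,2-dimethyl-2H-chromen-6-yl)ethanol F3. Treatment with N,N-diisopropylcarbamoyl chloride (Et3N, toluene, 90 °C) gives (1R)-1-(7-methoxy-2,2-dimethyl-2H-chromen-6-yl)ethyl N,N-diisopropylcarbamate F4.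
- In parallel, 17 is coupled with (pinacolatoboryl)methylzinc iodide, IZnCH2B(pin), under Pd(PPh3)4 in THF to give the allylboronate 2-(2-{5-(2-methyl-1,3-dioxolan-2-yl)-6-[(triisopropylsilyl)oxy]-1-benzofuran-2-yl}prop-2-en-1-yl)-4,4,5,5-tetramethyl-1,3,2-dioxaborolane F5.
- Deprotonation of F4 (s-BuLi, Et2O, −78 °C) gives, with retention, the lithiated carbamate F6. F5 adds with retention to give the lithium boronate complex F7. On warming (MgBr2·OEt2, MeOH) the allyl group migrates from boron to carbon with inversion, expelling the carbamate and giving 21.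

Step 14. The ligand may be mismatched with the C2 centre, so that facial selectivity at C4 is poor; the alkene may migrate into the chain; or the chromene alkene may be partly reduced. The fallback gives up stereoselection in favour of a chemoselective reduction and separation, setting out from 23 and returning at 24.
- Compound 23 is hydrogenated with RhCl(PPh3)3 (H2, 1 atm, benzene/EtOH, rt), which should reduce only the 1,1-disubstituted alkene.
- The two C4 epimers are separated by preparative HPLC on a neutral phase: 24 is carried on, and (2S,4R)-4-{5-acetyl-6-[(triisopropylsilyl)oxy]-1-benzofuran-2-yl}-2-(7-methoxy-2,2-dimethyl-2H-chromen-6-yl)pentan-2-ol F8 is set aside.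

Step 10. The electron-rich enol triflate may ionize or hydrolyse on isolation, or lose triflate to the alkyne under excess base. The fallback replaces it by an alkenyl iodide that cannot ionize in this way, setting out from 15 and returning at 21.
- Compound 15 is condensed with hydrazine hydrate (Et3N, EtOH, rt) to give 1-{5-(2-methyl-1,3-dioxolan-2-yl)-6-[(triisopropylsilyl)oxy]-1-benzofuran-2-yl}ethanone hydrazone F9.
- Iodine and 1,1,3,3-tetramethylguanidine (THF, 0 °C; Barton vinyl iodide synthesis) convert it into triisopropyl{[2-(1-iodoethenyl)-5-(2-methyl-1,3-dioxolan-2-yl)-1-benzofuran-6-yl]oxy}silane F10.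
- F10 is used in place of 17 under the conditions of step 11, where the KOTf already present also removes the iodide, to give 21.

**Further compounds**

F1 | step 11 | (7-methoxy-2,2-dimethyl-2H-chromen-6-yl)lithium | COc1cc2c(cc1[Li])C=CC(C)(C)O2
F2 | step 11 | 1-(7-methoxy-2,2-dimethyl-2H-chromen-6-yl)ethanone | COc1cc2c(cc1C(C)=O)C=CC(C)(C)O2
F3 | step 11 | (1R)-1-(7-methoxy-2,2-dimethyl-2H-chromen-6-yl)ethanol | COc1cc2c(cc1[C@@H](C)O)C=CC(C)(C)O2
F4 | step 11 | (1R)-1-(7-methoxy-2,2-dimethyl-2H-chromen-6-yl)ethyl N,N-diisopropylcarbamate | COc1cc2c(cc1[C@@H](C)OC(=O)N(C(C)C)C(C)C)C=CC(C)(C)O2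
F5 | step 11 | 2-(2-{5-(2-methyl-1,3-dioxolan-2-yl)-6-[(triisopropylsilyl)oxy]-1-benzofuran-2-yl}prop-2-en-1-yl)-4,4,5,5-tetramethyl-1,3,2-dioxaborolane | C=C(CB1OC(C)(C)C(C)(C)O1)c1cc2cc(C3(C)OCCO3)c(O[Si](C(C)C)(C(C)C)C(C)C)cc2o1
F6 | step 11 | lithiated carbamate, [1-(diisopropylcarbamoyloxy)-1-(7-methoxy-2,2-dimethyl-2H-chromen-6-yl)ethyl]lithium | COc1cc2c(cc1[C@@]([Li])(C)OC(=O)N(C(C)C)C(C)C)C=CC(C)(C)O2
F7 | step 11 | lithium boronate complex of F6 with F5 | [Li+].COc1cc2c(cc1[C@@]([B-]1(CC(=C)c3cc4cc(C5(C)OCCO5)c(O[Si](C(C)C)(C(C)C)C(C)C)cc4o3)OC(C)(C)C(C)(C)O1)(C)OC(=O)N(C(C)C)C(C)C)C=CC(C)(C)O2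
F8 | step 14 | (2S,4R)-4-{5-acetyl-6-[(triisopropylsilyl)oxy]-1-benzofuran-2-yl}-2-(7-methoxy-2,2-dimethyl-2H-chromen-6-yl)pentan-2-ol | COc1cc2c(cc1[C@@](C)(O)C[C@@H](C)c1cc3cc(C(C)=O)c(O[Si](C(C)C)(C(C)C)C(C)C)cc3o1)C=CC(C)(C)O2
F9 | step 10 | 1-{5-(2-methyl-1,3-dioxolan-2-yl)-6-[(triisopropylsilyl)oxy]-1-benzofuran-2-yl}ethanone hydrazone | CC(=NN)c1cc2cc(C3(C)OCCO3)c(O[Si](C(C)C)(C(C)C)C(C)C)cc2o1
F10 | step 10 | triisopropyl{[2-(1-iodoethenyl)-5-(2-methyl-1,3-dioxolan-2-yl)-1-benzofuran-6-yl]oxy}silane | C=C(I)c1cc2cc(C3(C)OCCO3)c(O[Si](C(C)C)(C(C)C)C(C)C)cc2o1
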